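Atom labels used throughout (target numbering): C1 carries the exocyclic methylene; C2 and C3 are ring CH2; C4 is the ring-fusion CH; C5 is the benzylic CH; C6 is the ether carbon with the methyl group; C7 and C8 are ring CH2; C9 is the cyclobutane CH next to CMe2; C10 is the cyclobutane CH bonded to C1; C11 is the cyclobutane CH2; C12 is CMe2; Ar1 is the arene carbon bonded to C5. In these labels the target is 4S,5S,6R,9R,10S.

## Analysis of the target

The target is a caryophyllene-type meroterpenoid. A 3,3-dimethylcyclobutane (C9–C12) is trans-fused to a nine-membered carbocycle (C1–C4, C6–C10) that bears an exocyclic methylene at C1. Through the C4–C6 bond this carbocycle is trans-fused to a dihydropyran whose arene is a 2,4-diformylphloroglucinol, and the benzylic carbon C5 of the pyran carries a phenyl group. There are five stereocentres: the trans pair C9/C10 on the cyclobutane and the contiguous triad C4, C5, C6. In the triad H4 and H5 are cis, H4 is trans to the C6 methyl, and the phenyl group lies on the same face as that methyl; the triad is related to the cyclobutane pair only across the medium ring. The sensitive groups are the 1,1-disubstituted alkene (acid), the tertiary alkyl aryl ether at C6 (Lewis acid), the two aryl aldehydes with their free phenols, and the doubly benzylic C5–H. The difficulty lies in the nine-membered ring, which resists end-to-end closure, combined with the fully substituted oxygen-bearing C6 and the need to set C4 and C6 against the remote cyclobutane. The strategy rests on the C4–C6 bond, which is common to the pyran and the nine-membered ring. C4 carries C5, which can be held at carboxyl level, and C6 carries an aryloxy group and a one-carbon residue that can be a shortened vinyl group. That pattern is what an ester-enolate Claisen shift onto an aryl enol ether leaves behind, and if the ester is a thirteen-membered lactone the same shift contracts it to the nine-membered ring.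

## Retrosynthetic reasoning

**41 to 38.** The phenols and aldehydes are uncovered last. The two O–CH3 bonds of 40 are cut by SN2 attack at methyl, because a Lewis acid would open the tertiary C6–O ether and attack the alkene. The two C–CHO bonds go back to the C–Br bonds of 38: aryl bromides pass through a methylenation that aldehydes would not survive, and electrophilic formylation needs acids that the exocyclic alkene does not tolerate.

**38 to 36.** The C1=CH2 bond is cut to the ketone 36. Bromination (37) is placed before the alkene exists.

**36 to 32.** At C5 both the C–H and the C–phenyl bond are disconnected, which leads through 35 and 33 to the aryl ketone 32. Forward, the phenyl group has to enter first and hydride second: the small nucleophile then comes in opposite the C6 methyl and gives H5 cis to H4, whereas the reverse order would give the C5 epimer.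

**32 to 28.** The C6 methyl is read as a vinyl group shortened by one carbon (30, 31). This is done on the chromanone, where the acyl group deactivates the arene toward the oxidant. It also means that no tertiary allylic ether is left when C5 is later ionised.

**28 to 26.** The Ar1–C5 bond is cut in the sense of an intramolecular Friedel–Crafts acylation. The acid on C4 and the aryloxy group on C6 of 26 are placed to close the six-membered pyranone, and the two ortho positions of the arene are equivalent.

**26 to 23 (key disconnection).** The C4–C6 bond is cut and the O–CH2 bond re-formed, which turns the nine-membered acid into the thirteen-membered lactone 23. This bond is chosen because it is the only one whose formation creates both ring-fusion centres in one suprafacial event and at the same time makes the medium ring from a ring that ordinary lactonisation can close. Forward, the shift has to deliver carboxyl and vinyl cis on the new ring and to choose the correct face relative to C9/C10.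

**23 to 21.** The lactone C5(=O)–O bond is cut to the seco acid 21.

**21 to 17.** The C5 carboxyl is traced back through 20 and 19 to the terminal alkene of 17. An alkene is the one latent carboxyl that survives the acetylide, aluminium hydride and copper steps before it. The allylic oxygen stays silylated meanwhile.

**17 to 15 and 16.** The C6–OAr bond is cut to the (Z)-alkenyl iodide 15 and the phenol 16. A coupling with retention is preferred to conjugate addition of 16 to an ynoate, because the thermodynamic adduct of that addition has the aryloxy group trans to the ester, which is the wrong geometry.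

**15 to 10.** The C6–I bond and the vinylic hydrogen come from trans-hydrometalation of the propargylic alcohol 12, and the CH2OH carbon is cut from the acetylide of 10.

**10 to 6.** The ketal goes back to ketone 9 and this to its cis epimer 8, so C10 is set by equilibration. The C1–C2 bond is cut to the acid 6 (as its chloride 7) and a four-carbon Grignard reagent.

**6 to 3.** The alkyne comes from the aldehyde of 5 by one-carbon homologation. Compound 5 comes from oxidative cleavage of the ring bond of ketone 3 that corresponds to C1···C6 of the target, by way of the silyl enol ether 4, which leaves the two arms at different oxidation levels.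

**3 to 1 and 2.** The cyclobutane is cut by a [2+2] disconnection to the enone 1 and the alkene 2. Forward this has to be enantioselective at the carbon that becomes C9.

## Alternatives that were turned down

Alternative 1: Here O–C6, C4–C6 and Ar1–C5 are cut together, which leads to the open-chain styryl diketone A1 and the phenol 16. In the forward step Me3SiOTf would condense the C6 methyl ketone of A1 with 16 to an aryloxy-substituted oxocarbenium ion. C4 of the styrene would attack it, and the C5 cation would be trapped by the ortho carbon, giving the tetracyclic ketone A2, which is the same compound as 36 of the present route. On step economy this alternative is clearly stronger: three bonds and two rings form in one operation, the C6 methyl and the phenyl group are present from the start, and A1 lies only a few steps from a cyclobutane keto-alkyne. Against it, a very electron-rich phenol tends to attack a ketone through carbon and not through oxygen, and the C1 ketone competes with the C6 ketone. The C4–C6 bond would close a nine-membered ring end to end through an open cation with no cyclic array to organise it. C4, C5 and C6 would be set in stepwise cationic events in which the styrene geometry is not transmitted and nothing relates the new centres to C9/C10. The chosen strategy costs many more steps, but it forms the same C4–C6 bond inside a six-membered pericyclic array, with C4 and C6 related by alkene geometry.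

Alternative 2: Here C3–C4 is cut and C1–C7 re-joined, so that the nine-membered enone A4 comes from the bicyclo[3.2.0]heptanol A3, which has a vinyl group on the carbinol carbon and the C6=C4 alkenyl group on the neighbouring carbon. In the forward step KH with 18-crown-6 would trigger the anionic oxy-Cope shift of A3 through a boat and open the five-membered ring to A4. This ring expansion is among the most dependable entries to nine-membered rings. C5 with both aryl groups and the C6 methyl are already in place, and C4 is set by transfer from an alkene held on the convex face of a rigid bicycle. On the relay of stereochemistry from the cyclobutane it is therefore stronger than the chosen route. Against it, A4 is cis-fused at C9/C10 and has to be epimerised. More seriously, the ether oxygen is not yet on C6: the pyran would have to be closed by removing one of three methyl ethers selectively and adding the phenol across the C6=C7 alkene. That addition goes through a C6 cation in a nine-membered ring that also holds a ketone, so the trans ring fusion is not assured and transannular reactions threaten. A3 itself, with its benzylic stereocentre and trisubstituted (E)-alkene, needs a long synthesis. The chosen strategy instead carries the C6–O bond in from the enol ether, so the oxygenated quaternary centre and C4 are formed together and C6 is never a cation.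

Alternative 3: Here C1–C2 is cut, which leads from the bis-deformyl dimethyl ether A6 to the open-chain chroman A5, with a vinyl group on C4 and a 1-iodovinyl group on C10. In the forward step 9-BBN-H would hydroborate the C4 vinyl group and Pd(dppf)Cl2 with Cs2CO3 would couple the resulting C2 borane with the iodoalkene. This closes the ring and installs the exocyclic methylene at once. The ketal and the methylenation step disappear, and A6 is two operations from the target. All five stereocentres are fixed beforehand by joining two enantiopure pieces, so the relation between the cyclobutane and the chroman centres is unambiguous. On that point it is stronger than the chosen route, where the relation rests on macrocycle conformation. Against it, the ring closure is an end-to-end formation of a nine-membered ring that contains two trans ring fusions. It must be run dilute, while transmetalation of the alkylborane is slow and β-hydride elimination, protodeboronation and intermolecular coupling compete. Failure would come at the last stage, on the most advanced material, and A5 needs its own solution for the quaternary C6. The chosen strategy tests its ring formation in mid-route and gives that step the entropy of a six-membered transition state.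

Key step: step 16

Assumptions: (1) the antipode of the oxazaborolidine used in step 1 is the one that gives (1R,6R)-3; (2) the trans-1,2-disubstituted cyclobutane is the thermodynamic isomer in step 6; (3) in step 16 the ketene acetal reaches the enol-ether face that leads to the (4R,6S) acid 26.

## Route

Step 1
Reactants: 1 cyclohex-2-en-1-one; 2 isobutene
Product: 3 (1R,6R)-7,7-dimethylbicyclo[4.2.0]octan-2-one (cis-fused)
Conditions: AlBr3-activated chiral oxazaborolidine (50 mol%), hν (366 nm), CH2Cl2, −75 °C; then basic Al2O3
Reagents that add atoms: none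
Why: Lewis-acid-catalysed enantioselective enone–alkene [2+2] photocycloaddition: the AlBr3-activated oxazaborolidine binds the enone, shifts its absorption to 366 nm and shields one face, and isobutene adds head-to-tail (CMe2 to the β-carbon) as is usual for cyclohexenone. Any trans-fused adduct epimerises to the cis ketone on basic Al2O3; only the β-carbon centre (C9 of the target) has to be set here, since C10 is corrected in step 6.

Step 2
Reactants: 3 (1R,6R)-7,7-dimethylbicyclo[4.2.0]octan-2-one
Product: 4 trimethyl{[(1R,6R)-7,7-dimethylbicyclo[4.2.0]oct-2-en-2-yl]oxy}silane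
Conditions: LiN(i-Pr)2, THF, −78 °C; Me3SiCl, Et3N
Reagents that add atoms: chlorotrimethylsilane, C[Si](C)(C)Cl
Why: Kinetic deprotonation takes the unhindered ring methylene and not the bridgehead C–H, whose enolate would place a double bond at the cyclobutane ring fusion; O-silylation gives the less substituted silyl enol ether.

Step 3
Reactants: 4 trimethyl{[(1R,6R)-7,7-dimethylbicyclo[4.2.0]oct-2-en-2-yl]oxy}silane
Product: 5 (1R,2R)-3,3-dimethyl-2-(3-oxopropyl)cyclobutane-1-carboxylic acid (cis)
Conditions: O3, CH2Cl2, −78 °C; Me2S, −78 °C → rt; H2O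
Reagents that add atoms: ozone, [O-][O+]=O
Why: Ozonolysis of a silyl enol ether cleaves the C=C bond to a silyl ester and an aldehyde, and the silyl ester hydrolyses on work-up. The two arms of the cyclobutane thus emerge differentiated, the acid (C1) on C10 and the aldehyde (C6) at the end of the C9 arm.

Step 4
Reactants: 5 (1R,2R)-3,3-dimethyl-2-(3-oxopropyl)cyclobutane-1-carboxylic acid
Product: 6 (1R,2R)-2-(but-3-yn-1-yl)-3,3-dimethylcyclobutane-1-carboxylic acid (cis)
Conditions: dimethyl (1-diazo-2-oxopropyl)phosphonate, K2CO3 (3 equiv), MeOH, 0 °C → rt; then aq. KHSO4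
Reagents that add atoms: dimethyl (1-diazo-2-oxopropyl)phosphonate, CC(=O)C(=[N+]=[N-])P(=O)(OC)OC
Why: Ohira–Bestmann (Seyferth–Gilbert) homologation turns the aldehyde into the terminal alkyne, with C6 as the internal alkyne carbon; the carboxylate is inert under these conditions.

Step 5
Reactants: 6 (1R,2R)-2-(but-3-yn-1-yl)-3,3-dimethylcyclobutane-1-carboxylic acid
Product: 8 1-[(1R,2R)-2-(but-3-yn-1-yl)-3,3-dimethylcyclobutyl]pent-4-en-1-one (cis), via acid chloride 7 (not isolated)
Conditions: (COCl)2, cat. DMF, CH2Cl2, 0 °C → rt; evaporate; but-3-enylMgBr, Fe(acac)3 (3 mol%), THF, −78 °C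
Reagents that add atoms: but-3-enylmagnesium bromide, C=CCC[Mg]Br; oxalyl chloride, O=C(Cl)C(=O)Cl (chlorine of 7 only)
Why: Iron-catalysed acylation of a Grignard reagent by an acid chloride stops at the ketone and is fast enough at −78 °C that the alkyne C–H is left alone. It forms the C1–C2 bond and brings in C2–C5, with C5 masked as the terminal alkene carbon.

Step 6
Reactants: 8 1-[(1R,2R)-2-(but-3-yn-1-yl)-3,3-dimethylcyclobutyl]pent-4-en-1-one
Product: 9 1-[(1S,2R)-2-(but-3-yn-1-yl)-3,3-dimethylcyclobutyl]pent-4-en-1-one (trans)
Conditions: NaOMe (0.2 equiv), MeOH, rt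
Reagents that add atoms: none
Why: Base-mediated equilibration α to the ketone; the trans-1,2-disubstituted cyclobutane should be the thermodynamic isomer, which sets C10 (S) relative to C9 (R).

Step 7
Reactants: 9 1-[(1S,2R)-2-(but-3-yn-1-yl)-3,3-dimethylcyclobutyl]pent-4-en-1-one
Product: 10 2-(but-3-en-1-yl)-2-[(1S,2R)-2-(but-3-yn-1-yl)-3,3-dimethylcyclobutyl]-1,3-dioxolane
Conditions: HOCH2CH2OH, TsOH·H2O (cat.), benzene, reflux (Dean–Stark)
Reagents that add atoms: ethane-1,2-diol, OCCO
Why: Acid-catalysed ketalisation with removal of water; C10 is already in its stable configuration, so enolisation under acid does no harm. The ketal removes the C1 carbonyl from the organometallic and enolate chemistry that follows and has to be in place before the acid-labile enol ether is made.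

Step 8
Reactants: 10 2-(but-3-en-1-yl)-2-[(1S,2R)-2-(but-3-yn-1-yl)-3,3-dimethylcyclobutyl]-1,3-dioxolane
Product: 12 5-{(1R,2S)-2-[2-(but-3-en-1-yl)-1,3-dioxolan-2-yl]-4,4-dimethylcyclobutyl}pent-2-yn-1-ol, via lithium acetylide 11 (not isolated)
Conditions: n-BuLi, THF, −78 °C; (CH2O)n, −78 °C → rt
Reagents that add atoms: formaldehyde (as paraformaldehyde), C=O; n-butyllithium, [Li]CCCC (lithium of 11 only)
Why: Deprotonation of the terminal alkyne and addition of the acetylide to formaldehyde gives the propargylic alcohol.

Step 9
Reactants: 12 5-{(1R,2S)-2-[2-(but-3-en-1-yl)-1,3-dioxolan-2-yl]-4,4-dimethylcyclobutyl}pent-2-yn-1-ol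
Product: 14 (2Z)-5-{(1R,2S)-2-[2-(but-3-en-1-yl)-1,3-dioxolan-2-yl]-4,4-dimethylcyclobutyl}-3-iodopent-2-en-1-ol, via alkenylalanate 13 (not isolated)
Conditions: NaAlH2(OCH2CH2OMe)2, THF, 0 °C → rt; EtOAc; I2, −78 °C
Reagents that add atoms: iodine, II; NaAlH2(OCH2CH2OMe)2, [Na+].COCCO[AlH2-]OCCOC (aluminate fragment of 13 only)
Why: Hydroxyl-directed trans-hydroalumination places aluminium on C6 in a five-membered alkoxyalanate, and iodine replaces it with retention to give the (Z)-3-iodoallylic alcohol only. This fixes the later enol-ether geometry (C7 anti to the CH2O carbon) independently of any thermodynamic preference.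

Step 10
Reactants: 14 (2Z)-5-{(1R,2S)-2-[2-(but-3-en-1-yl)-1,3-dioxolan-2-yl]-4,4-dimethylcyclobutyl}-3-iodopent-2-en-1-ol
Product: 15 tert-butyldimethylsilyl ether of 14
Conditions: t-BuMe2SiCl, imidazole, CH2Cl2, rt
Reagents that add atoms: tert-butyl(chloro)dimethylsilane, CC(C)(C)[Si](C)(C)Cl
Why: Silylation of the primary allylic alcohol, which must not compete in the C–O coupling and must be distinguished from the alcohol made in step 12.

Step 11
Reactants: 15 tert-butyldimethylsilyl ether of 14; 16 3,5-dimethoxyphenol
Product: 17 tert-butyl{[(2Z)-5-{(1R,2S)-2-[2-(but-3-en-1-yl)-1,3-dioxolan-2-yl]-4,4-dimethylcyclobutyl}-3-(3,5-dimethoxyphenoxy)pent-2-en-1-yl]oxy}dimethylsilane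
Conditions: CuI (10 mol%), N,N-dimethylglycine hydrochloride (30 mol%), Cs2CO3, 1,4-dioxane, 80 °C
Reagents that add atoms: none
Why: Ullmann-type copper-catalysed C–O coupling of an alkenyl iodide with a phenol, which goes with retention of alkene geometry and at the phenol oxygen. It gives the (Z)-aryl enol ether; from here on aqueous acid is avoided.

Step 12
Reactants: 17 (Z)-aryl enol ether silyl ether
Product: 19 4-(2-{(1S,2R)-2-[(3Z)-5-(tert-butyldimethylsilyloxy)-3-(3,5-dimethoxyphenoxy)pent-3-en-1-yl]-3,3-dimethylcyclobutyl}-1,3-dioxolan-2-yl)butan-1-ol, via alkylborane 18 (not isolated)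
Conditions: 9-BBN-H, THF, 0 °C → rt; NaOH, H2O2, 0 °C
Reagents that add atoms: hydrogen peroxide, OO; 9-borabicyclo[3.3.1]nonane, B1C2CCCC1CCC2 (boryl group of 18 only)
Why: Hydroboration–oxidation: 9-BBN-H takes the monosubstituted alkene and leaves the hindered trisubstituted enol ether, and basic peroxide harms neither enol ether nor ketal nor silyl ether. C5 is now at the alcohol level.

Step 13
Reactants: 19 primary alcohol
Product: 20 4-(2-{(1S,2R)-2-[(3Z)-5-(tert-butyldimethylsilyloxy)-3-(3,5-dimethoxyphenoxy)pent-3-en-1-yl]-3,3-dimethylcyclobutyl}-1,3-dioxolan-2-yl)butanoic acid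
Conditions: Pr4N[RuO4] (10 mol%), NMO·H2O (10 equiv), MeCN, rt
Reagents that add atoms: water (from NMO·H2O), O
Why: Perruthenate-catalysed oxidation with NMO monohydrate takes a primary alcohol through the aldehyde hydrate to the acid under neutral conditions, which the enol ether, the ketal and the electron-rich arene should tolerate.

Step 14
Reactants: 20 silyl ether acid
Product: 21 4-(2-{(1S,2R)-2-[(3Z)-3-(3,5-dimethoxyphenoxy)-5-hydroxypent-3-en-1-yl]-3,3-dimethylcyclobutyl}-1,3-dioxolan-2-yl)butanoic acid (seco acid)
Conditions: Bu4NF, THF, 0 °C → rt; pH 6 phosphate buffer; used at once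
Reagents that add atoms: none
Why: Fluoride cleavage of the silyl ether; the buffered work-up is needed because the aryl enol ether hydrolyses in aqueous acid.

Step 15
Reactants: 21 seco acid
Product: 23 thirteen-membered (Z)-aryloxy-enol-ether lactone (9R,10S), via mixed anhydride 22 (not isolated)
Conditions: 2,4,6-Cl3C6H2COCl, Et3N, THF, rt; then slow addition to DMAP, toluene, 60 °C (2 mM)
Reagents that add atoms: 2,4,6-trichlorobenzoyl chloride, O=C(Cl)c1c(Cl)cc(Cl)cc1Cl (aroyl group of 22 only)
Why: Yamaguchi macrolactonisation under high dilution. The ring alkene and the trans-cyclobutane limit the conformations of the seco acid, and a thirteen-membered ring is large enough to close by ordinary ester formation.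

Step 16
Reactants: 23 thirteen-membered lactone
Product: 26 nine-membered ring acid with CO2H on C4 and vinyl plus 3,5-dimethoxyphenoxy on C6 (C1 dioxolane; 4R,6S,9R,10S), via silyl ketene acetal 24 (not isolated), via trimethylsilyl ester 25 (not isolated)
Conditions: LiN(i-Pr)2, Me3SiCl–Et3N, THF, −78 °C → rt, then 60 °C; aq. K2CO3, then NaH2PO4 (pH 5)
Reagents that add atoms: chlorotrimethylsilane, C[Si](C)(C)Cl (silyl groups of 24 and 25 only)
Why: LiN(i-Pr)2 removes a C4 proton (the only enolisable position, C1 being a ketal) from the s-trans lactone, and Me3SiCl present in the flask traps the enolate as the (E)-silyl ketene acetal 24, in which C3 is syn to the ring oxygen, the geometry that lithium amides give with esters in THF. On warming, 24 undergoes the [3,3]-sigmatropic Ireland–Claisen shift across the ring: C4 bonds to the enol-ether carbon C6 while the O–CH2 bond breaks, so the ester oxygen and the three allyl carbons leave the ring and silyl ester 25 results, which is hydrolysed to 26. The closest known reactions are the Ireland–Claisen ring contraction of macrocyclic allylic lactones to carbocycles four atoms smaller and ester-enolate Claisen shifts onto the oxygen-bearing terminus of 3-alkoxyallyl esters. The nine-membered ring is thus closed by transannular bond formation through a six-membered chair-like pericyclic array and not by end-to-end cyclisation; the tether C3–C2–C1–C10–C9–C8–C7 leaves C4 from a pseudo-axial and C6 from a pseudo-equatorial position, a gauche arrangement that a nine-membered ring accommodates. C4 and C6 are set relative to each other by the two alkene geometries in this chair: a ketene acetal with C3 syn to the ring oxygen together with the (Z)-enol ether (C7 anti to the CH2O carbon) puts carboxyl and vinyl cis on the new ring, the relation that later becomes the trans-fused pyran, whereas the opposite ketene acetal geometry would give the C4 epimer through a chair. Their sense relative to C9 and C10 is decided by which enol-ether face the ketene acetal can reach, that is, by the conformation that the trans-cyclobutane and the C1 ketal impose on the macrocycle, and this is not secured by precedent. The step needs the sigmatropic shift to outrun ketene formation from the enolate (hence silylation in situ) and the aromatic Claisen shift or ionisation of the tertiary allyl aryl ether in 26 (hence no more than 60 °C); the silyloxy group on C5 and the aryloxy group on C6 both accelerate the shift.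

Step 17
Reactants: 26 nine-membered ring acid
Product: 28 C6-vinyl 5,7-dimethoxychromanone (C5 ketone; C1 dioxolane; 4R,6S,9R,10S), via mixed trifluoroacetic anhydride 27 (not isolated)
Conditions: (CF3CO)2O, CH2Cl2, 0 °C; NaHCO3 quench
Reagents that add atoms: trifluoroacetic anhydride, O=C(OC(=O)C(F)(F)F)C(F)(F)F (trifluoroacetyl group of 27 only)
Why: Intramolecular Friedel–Crafts acylation through the mixed anhydride: the 3,5-dimethoxyphenoxy ring is attacked at one of its two equivalent ortho positions and the six-membered pyranone closes. The trans relation of carboxyl and aryloxy on the nine-membered ring becomes the trans ring fusion; no strong Lewis acid is used, because of the ketal and the tertiary allylic ether.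

Step 18
Reactants: 28 C6-vinyl chromanone
Product: 30 C6-hydroxymethyl chromanone (4R,6R,9R,10S), via aldehyde 29 (not isolated)
Conditions: O3, CH2Cl2–MeOH, −78 °C; then NaBH4, −78 → 0 °C
Reagents that add atoms: ozone, [O-][O+]=O
Why: Ozonolysis of the monosubstituted alkene, which should be faster than attack on the arene now that it carries the acyl group. At low temperature NaBH4 reduces the α-aryloxy aldehyde but not the strongly donor-substituted aryl ketone.

Step 19
Reactants: 30 C6-hydroxymethyl chromanone
Product: 31 O-alkyl imidazole-1-carbothioate of 30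
Conditions: 1,1'-thiocarbonyldiimidazole, DMAP (cat.), CH2Cl2, 40 °C
Reagents that add atoms: 1,1'-thiocarbonyldiimidazole, S=C(n1ccnc1)n1ccnc1
Why: Thioacylation of the primary alcohol, the first half of a Barton–McCombie deoxygenation.

Step 20
Reactants: 31 O-alkyl imidazole-1-carbothioate
Product: 32 C6-methyl 5,7-dimethoxychromanone (C1 dioxolane; 4R,6R,9R,10S)
Conditions: Bu3SnH, AIBN (cat.), toluene, 100 °C
Reagents that add atoms: none
Why: Barton–McCombie radical deoxygenation: the primary radical is reduced by Bu3SnH and leaves the C6 methyl group. The conditions are neutral, so the β-aryloxy ketone is not exposed to base.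

Step 21
Reactants: 32 C6-methyl chromanone
Product: 33 C5 tertiary alcohol with phenyl on C5 (4S,6R,9R,10S; C5 either configuration)
Conditions: PhMgBr, CeCl3, THF, −78 → 0 °C
Reagents that add atoms: phenylmagnesium bromide, Br[Mg]c1ccccc1
Why: Organocerium addition: the phenylcerium reagent adds to the hindered, enolisable aryl ketone without deprotonating C4, which would open the pyranone by β-elimination of the aryloxide. The configuration of the carbinol carbon does not matter, because it is ionised in the next step.

Step 22
Reactants: 33 C5 tertiary alcohol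
Product: 35 chroman ketal with H and phenyl on C5 (4S,5S,6R,9R,10S), via benzylic cation 34 (not isolated)
Conditions: Et3SiH (10 equiv), CF3CO2H, CH2Cl2, −40 °C; NaHCO3
Reagents that add atoms: none
Why: Ionic hydrogenation: the acid ionises the tertiary diarylcarbinol to a cation stabilised by the 2,4,6-trioxygenated ring, and Et3SiH delivers hydride to the face opposite the pseudo-axial C6 methyl group, which gives H5 cis to H4 and the phenyl group on the methyl face. Low temperature and excess silane are used so that capture outruns elimination to the chromene, which would put C4 at risk.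

Step 23
Reactants: 35 chroman ketal
Product: 36 tetracyclic C1 ketone, 5,7-dimethyl ether (4S,5S,6R,9R,10S)
Conditions: 1 M HCl, THF, rt
Reagents that add atoms: water, O
Why: Acid hydrolysis of the dioxolane; the trans ring fusion at C10 is the stable one in this ring system, so enolisation of the freed ketone is harmless, and the tertiary alkyl aryl ether is no longer allylic.

Step 24
Reactants: 36 tetracyclic C1 ketone
Product: 37 dibromo ketone (bromine on both free arene positions)
Conditions: NBS (2.1 equiv), MeCN, 0 °C
Reagents that add atoms: N-bromosuccinimide, O=C1CCC(=O)N1Br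
Why: Electrophilic aromatic bromination of the two remaining ring positions, each activated by three oxygen substituents; it is done before the alkene exists.

Step 25
Reactants: 37 dibromo ketone
Product: 38 dibromo compound with exocyclic methylene at C1
Conditions: Ph3PCH3Br, KOt-Bu, toluene, 60 °C
Reagents that add atoms: methyltriphenylphosphonium bromide, [Br-].C[P+](c1ccccc1)(c1ccccc1)c1ccccc1
Why: Wittig methylenation of the hindered ketone; aryl bromides are inert to the ylide, and the basic medium cannot harm C10, which is already in its stable configuration.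

Step 26
Reactants: 38 dibromo alkene
Product: 40 diformyl dimethyl ether of the target, via dilithioarene 39 (not isolated)
Conditions: t-BuLi (4.2 equiv), THF, −78 °C; DMF, −78 °C → rt; aq. NH4Cl
Reagents that add atoms: N,N-dimethylformamide, CN(C)C=O; tert-butyllithium, [Li]C(C)(C)C (lithium of 39 only)
Why: Bromine–lithium exchange at both positions and formylation of the aryllithium with DMF; at −78 °C exchange is faster than deprotonation of C5–H or of the allylic positions.

Step 27
Reactants: 40 diformyl dimethyl ether
Product: 41 target CNP0253700.3 (4S,5S,6R,9R,10S)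
Conditions: NaSEt (excess), DMF, 100 °C; dilute HCl
Reagents that add atoms: none
Why: Nucleophilic (SN2) demethylation by thiolate: both methoxy groups are ortho to a formyl group and so leave as stabilised phenoxides, whereas the tertiary C6–O ether cannot be attacked in an SN2 sense. No Lewis acid meets the exocyclic alkene.

## Compound list

1 | cyclohex-2-en-1-one | O=C1C=CCCC1 | starting material
2 | isobutene | C=C(C)C | starting material
3 | (1R,6R)-7,7-dimethylbicyclo[4.2.0]octan-2-one (cis-fused) | O=C1[C@@H]2CC(C)(C)[C@@H]2CCC1 | intermediate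
4 | trimethyl{[(1R,6R)-7,7-dimethylbicyclo[4.2.0]oct-2-en-2-yl]oxy}silane | C[Si](C)(C)OC1=CCC[C@@H]2[C@H]1CC2(C)C | intermediate
5 | (1R,2R)-3,3-dimethyl-2-(3-oxopropyl)cyclobutane-1-carboxylic acid (cis) | OC(=O)[C@@H]1CC(C)(C)[C@@H]1CCC=O | intermediate
6 | (1R,2R)-2-(but-3-yn-1-yl)-3,3-dimethylcyclobutane-1-carboxylic acid (cis) | OC(=O)[C@@H]1CC(C)(C)[C@@H]1CCC#C | intermediate
7 | (1R,2R)-2-(but-3-yn-1-yl)-3,3-dimethylcyclobutane-1-carbonyl chloride (not isolated) | ClC(=O)[C@@H]1CC(C)(C)[C@@H]1CCC#C | intermediate
8 | 1-[(1R,2R)-2-(but-3-yn-1-yl)-3,3-dimethylcyclobutyl]pent-4-en-1-one (cis) | C=CCCC(=O)[C@@H]1CC(C)(C)[C@@H]1CCC#C | intermediate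
9 | 1-[(1S,2R)-2-(but-3-yn-1-yl)-3,3-dimethylcyclobutyl]pent-4-en-1-one (trans) | C=CCCC(=O)[C@H]1CC(C)(C)[C@@H]1CCC#C | intermediate
10 | 2-(but-3-en-1-yl)-2-[(1S,2R)-2-(but-3-yn-1-yl)-3,3-dimethylcyclobutyl]-1,3-dioxolane | C=CCCC1(OCCO1)[C@H]2CC(C)(C)[C@@H]2CCC#C | intermediate
11 | lithium acetylide of 10 (not isolated) | C=CCCC1(OCCO1)[C@H]2CC(C)(C)[C@@H]2CCC#C[Li] | intermediate
12 | 5-{(1R,2S)-2-[2-(but-3-en-1-yl)-1,3-dioxolan-2-yl]-4,4-dimethylcyclobutyl}pent-2-yn-1-ol | C=CCCC1(OCCO1)[C@H]2CC(C)(C)[C@@H]2CCC#CCO | intermediate
13 | cyclic sodium alkenylalanate of 12, aluminium on C6 and on the alkoxide oxygen (not isolated) | C=CCCC1(OCCO1)[C@H]2CC(C)(C)[C@@H]2CCC3=CCO[Al-]3(OCCOC)OCCOC.[Na+] | intermediate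
14 | (2Z)-5-{(1R,2S)-2-[2-(but-3-en-1-yl)-1,3-dioxolan-2-yl]-4,4-dimethylcyclobutyl}-3-iodopent-2-en-1-ol | C=CCCC1(OCCO1)[C@H]2CC(C)(C)[C@@H]2CC/C(I)=C/CO | intermediate
15 | tert-butyldimethylsilyl ether of 14 | C=CCCC1(OCCO1)[C@H]2CC(C)(C)[C@@H]2CC/C(I)=C/CO[Si](C)(C)C(C)(C)C | intermediate
16 | 3,5-dimethoxyphenol | COc1cc(O)cc(OC)c1 | starting material
17 | tert-butyl{[(2Z)-5-{(1R,2S)-2-[2-(but-3-en-1-yl)-1,3-dioxolan-2-yl]-4,4-dimethylcyclobutyl}-3-(3,5-dimethoxyphenoxy)pent-2-en-1-yl]oxy}dimethylsilane | C=CCCC1(OCCO1)[C@H]2CC(C)(C)[C@@H]2CC/C(Oc3cc(OC)cc(OC)c3)=C/CO[Si](C)(C)C(C)(C)C | intermediate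
18 | B-alkyl-9-borabicyclo[3.3.1]nonane from 17, boron on C5 (not isolated) | C1CCC2CCCC1B2CCCCC3(OCCO3)[C@H]4CC(C)(C)[C@@H]4CC/C(Oc5cc(OC)cc(OC)c5)=C/CO[Si](C)(C)C(C)(C)C | intermediate
19 | 4-(2-{(1S,2R)-2-[(3Z)-5-(tert-butyldimethylsilyloxy)-3-(3,5-dimethoxyphenoxy)pent-3-en-1-yl]-3,3-dimethylcyclobutyl}-1,3-dioxolan-2-yl)butan-1-ol | OCCCCC1(OCCO1)[C@H]2CC(C)(C)[C@@H]2CC/C(Oc3cc(OC)cc(OC)c3)=C/CO[Si](C)(C)C(C)(C)C | intermediate
20 | 4-(2-{(1S,2R)-2-[(3Z)-5-(tert-butyldimethylsilyloxy)-3-(3,5-dimethoxyphenoxy)pent-3-en-1-yl]-3,3-dimethylcyclobutyl}-1,3-dioxolan-2-yl)butanoic acid | OC(=O)CCCC1(OCCO1)[C@H]2CC(C)(C)[C@@H]2CC/C(Oc3cc(OC)cc(OC)c3)=C/CO[Si](C)(C)C(C)(C)C | intermediate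
21 | 4-(2-{(1S,2R)-2-[(3Z)-3-(3,5-dimethoxyphenoxy)-5-hydroxypent-3-en-1-yl]-3,3-dimethylcyclobutyl}-1,3-dioxolan-2-yl)butanoic acid (seco acid) | OC(=O)CCCC1(OCCO1)[C@H]2CC(C)(C)[C@@H]2CC/C(Oc3cc(OC)cc(OC)c3)=C/CO | intermediate
22 | mixed anhydride of 21 with 2,4,6-trichlorobenzoic acid (not isolated) | O=C(CCCC1(OCCO1)[C@H]2CC(C)(C)[C@@H]2CC/C(Oc3cc(OC)cc(OC)c3)=C/CO)OC(=O)c4c(Cl)cc(Cl)cc4Cl | intermediate
23 | thirteen-membered lactone, ring C5(=O)–C4–C3–C2–C1(dioxolane)–C10–C9–C8–C7–C6(OAr)=CH–CH2–O, (Z)-enol ether, Ar = 3,5-dimethoxyphenyl, 9R,10S | O=C1CCCC2(OCCO2)[C@H]3CC(C)(C)[C@@H]3CC/C(Oc3cc(OC)cc(OC)c3)=C/CO1 | intermediate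
24 | (E)-trimethylsilyl ketene acetal of 23, C3 syn to the ring oxygen (not isolated) | C[Si](C)(C)O/C1=C/CCC2(OCCO2)[C@H]3CC(C)(C)[C@@H]3CC/C(Oc4cc(OC)cc(OC)c4)=C/CO1 | intermediate
25 | trimethylsilyl ester of 26 (not isolated) | C[Si](C)(C)OC(=O)[C@@H]1CCC2(OCCO2)[C@H]3CC(C)(C)[C@@H]3CC[C@@]1(C=C)Oc1cc(OC)cc(OC)c1 | intermediate
26 | nine-membered ring acid: CO2H on C4, vinyl and 3,5-dimethoxyphenoxy on C6, C1 dioxolane, carboxyl and vinyl cis, trans-cyclobutane (4R,6S,9R,10S) | OC(=O)[C@@H]1CCC2(OCCO2)[C@H]3CC(C)(C)[C@@H]3CC[C@@]1(C=C)Oc1cc(OC)cc(OC)c1 | intermediate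
27 | mixed trifluoroacetic anhydride of 26 (not isolated) | O=C(OC(=O)C(F)(F)F)[C@@H]1CCC2(OCCO2)[C@H]3CC(C)(C)[C@@H]3CC[C@@]1(C=C)Oc1cc(OC)cc(OC)c1 | intermediate
28 | trans-fused 5,7-dimethoxychromanone: C5 ketone, vinyl on C6, C1 dioxolane (4R,6S,9R,10S) | C12(OCCO1)CC[C@H]3C(=O)c4c(OC)cc(OC)cc4O[C@]3(C=C)CC[C@@H]5[C@@H]2CC5(C)C | intermediate
29 | C6 aldehyde from 28 (not isolated) | C12(OCCO1)CC[C@H]3C(=O)c4c(OC)cc(OC)cc4O[C@]3(C=O)CC[C@@H]5[C@@H]2CC5(C)C | intermediate
30 | chromanone with CH2OH on C6 (4R,6R,9R,10S) | C12(OCCO1)CC[C@H]3C(=O)c4c(OC)cc(OC)cc4O[C@]3(CO)CC[C@@H]5[C@@H]2CC5(C)C | intermediate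
31 | O-alkyl imidazole-1-carbothioate of 30 | C12(OCCO1)CC[C@H]3C(=O)c4c(OC)cc(OC)cc4O[C@]3(COC(=S)n6ccnc6)CC[C@@H]5[C@@H]2CC5(C)C | intermediate
32 | chromanone with methyl on C6, C1 dioxolane (4R,6R,9R,10S) | C12(OCCO1)CC[C@H]3C(=O)c4c(OC)cc(OC)cc4O[C@]3(C)CC[C@@H]5[C@@H]2CC5(C)C | intermediate
33 | tertiary alcohol: OH and phenyl on C5 (4S,6R,9R,10S; C5 either configuration) | C12(OCCO1)CC[C@H]3C(O)(c6ccccc6)c4c(OC)cc(OC)cc4O[C@]3(C)CC[C@@H]5[C@@H]2CC5(C)C | intermediate
34 | C5 diarylmethyl cation from 33 (not isolated) | C12(OCCO1)CC[C@H]3[C+](c6ccccc6)c4c(OC)cc(OC)cc4O[C@]3(C)CC[C@@H]5[C@@H]2CC5(C)C | intermediate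
35 | chroman with H and phenyl on C5, C1 dioxolane (4S,5S,6R,9R,10S) | C12(OCCO1)CC[C@H]3[C@@H](c6ccccc6)c4c(OC)cc(OC)cc4O[C@]3(C)CC[C@@H]5[C@@H]2CC5(C)C | intermediate
36 | tetracyclic C1 ketone, 5,7-dimethyl ether (4S,5S,6R,9R,10S) | O=C1CC[C@H]2[C@@H](c3ccccc3)c3c(OC)cc(OC)cc3O[C@]2(C)CC[C@@H]2[C@@H]1CC2(C)C | intermediate
37 | dibromo derivative of 36, bromine on both free arene positions | O=C1CC[C@H]2[C@@H](c3ccccc3)c3c(OC)c(Br)c(OC)c(Br)c3O[C@]2(C)CC[C@@H]2[C@@H]1CC2(C)C | intermediate
38 | dibromo compound with exocyclic methylene at C1 | C=C1CC[C@H]2[C@@H](c3ccccc3)c3c(OC)c(Br)c(OC)c(Br)c3O[C@]2(C)CC[C@@H]2[C@@H]1CC2(C)C | intermediate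
39 | dilithioarene from 38 (not isolated) | C=C1CC[C@H]2[C@@H](c3ccccc3)c3c(OC)c([Li])c(OC)c([Li])c3O[C@]2(C)CC[C@@H]2[C@@H]1CC2(C)C | intermediate
40 | diformyl dimethyl ether of the target | C=C1CC[C@H]2[C@@H](c3ccccc3)c3c(OC)c(C=O)c(OC)c(C=O)c3O[C@]2(C)CC[C@@H]2[C@@H]1CC2(C)C | intermediate
41 | CNP0253700.3 (4S,5S,6R,9R,10S) | C=C1CC[C@H]2[C@@H](c3ccccc3)c3c(O)c(C=O)c(O)c(C=O)c3O[C@]2(C)CC[C@@H]2[C@@H]1CC2(C)C | target

## Step count and least certain steps

Total: 27 steps. Longest linear sequence: 27 steps from 1 (16 is commercial and enters at step 11).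

**Step 16 (key step).** Three things may go wrong. The shift may take place on the enol-ether face that gives the C4/C6 pair with the wrong sense relative to C9/C10, because face selection rests only on the conformation of the macrocycle. Enolisation may give the ketene acetal with C3 anti to the ring oxygen, whose chair would put carboxyl and vinyl trans. Heating may trigger ionisation of the 3-aryloxyallyl ester or an aromatic Claisen shift of the product. The fallback gives up the ring contraction and sets out from ketone 9. Hydration of the terminal alkyne (HgSO4 cat., aqueous H2SO4–THF) would give 4-[(1R,2S)-4,4-dimethyl-2-(pent-4-enoyl)cyclobutyl]butan-2-one F1. Cross-metathesis with styrene (second-generation Grubbs catalyst) would give (4E)-1-[(1S,2R)-3,3-dimethyl-2-(3-oxobutyl)cyclobutyl]-5-phenylpent-4-en-1-one F2, the same compound as A1. Treatment of F2 with 16 and Me3SiOTf would then be expected to join O–C6, C4–C6 and Ar1–C5 in a cationic annulation and to return to the route at ketone 36. This path is much shorter, but it has none of the pericyclic control, so diastereomers would have to be separated.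

**Step 11.** The hindered trisubstituted alkenyl iodide may undergo oxidative addition slowly, so that dehydroiodination to the alkyne or allene, or C-arylation of the very electron-rich phenol, takes over. The fallback sets out from alkyne 10. Deprotonation with n-BuLi and trapping with methyl chloroformate would give methyl 5-{(1R,2S)-2-[2-(but-3-en-1-yl)-1,3-dioxolan-2-yl]-4,4-dimethylcyclobutyl}pent-2-ynoate F3. Conjugate addition of 16 under kinetic control (substoichiometric Cs2CO3, MeCN, 0 °C; anti addition) would give the methyl (2Z)-3-(3,5-dimethoxyphenoxy)pent-2-enoate F4, from which any (E)-isomer formed by equilibration would be removed. Reduction with i-Bu2AlH would give the (2Z)-3-(3,5-dimethoxyphenoxy)pent-2-en-1-ol F5, and silylation as in step 10 returns to 17.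

**Step 22.** Hydride delivery may show poor facial selectivity, or the cation may lose the C4 proton to give a chromene, whose reprotonation would scramble C4. The fallback sets out from carbinol 33. Deliberate dehydration (MsCl, Et3N) would give the 4-phenyl-2H-chromene F6 with a C4=C5 double bond. Catalytic hydrogenation (H2, Pd on carbon, or [Ir(cod)(PCy3)(py)]PF6) adds both hydrogens to one face, which guarantees H4 cis to H5, and should do so opposite the C6 methyl group; this returns to 35.

**Step 1.** The enantioselectivity may be insufficient, or the sense of induction may be the opposite of that assumed. The fallback sets out from 1 and 2: irradiation without the Lewis acid gives racemic 3, and steps 2 to 4 carried out on the racemate give racemic 6. Resolution through the salt 1-phenylethylammonium (1R,2R)-2-(but-3-yn-1-yl)-3,3-dimethylcyclobutane-1-carboxylate F7 (made from whichever enantiomer of the amine crystallises with the wanted acid), followed by acidification, returns to 6.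

**Step 26.** The second bromine–lithium exchange may be incomplete, or an aryllithium may be protonated, leaving monoaldehyde. The fallback sets out from ketone 36. Wittig methylenation as in step 25 would give the bis-deformyl dimethyl ether F8, the same compound as A6. Demethylation with NaSEt in DMF at 150 °C would give the 5,7-dihydroxychroman F9. Twofold ortho-formylation of the free phenol with MgCl2, Et3N and paraformaldehyde in MeCN, under basic conditions that spare the alkene, returns to the target 41.

## Further compounds

F1 | step 16 | 4-[(1R,2S)-4,4-dimethyl-2-(pent-4-enoyl)cyclobutyl]butan-2-one | C=CCCC(=O)[C@H]1CC(C)(C)[C@@H]1CCC(C)=O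
F2 | step 16 | (4E)-1-[(1S,2R)-3,3-dimethyl-2-(3-oxobutyl)cyclobutyl]-5-phenylpent-4-en-1-one | O=C(CC/C=C/c1ccccc1)[C@H]2CC(C)(C)[C@@H]2CCC(C)=O
F3 | step 11 | methyl 5-{(1R,2S)-2-[2-(but-3-en-1-yl)-1,3-dioxolan-2-yl]-4,4-dimethylcyclobutyl}pent-2-ynoate | C=CCCC1(OCCO1)[C@H]2CC(C)(C)[C@@H]2CCC#CC(=O)OC
F4 | step 11 | methyl (2Z)-5-{(1R,2S)-2-[2-(but-3-en-1-yl)-1,3-dioxolan-2-yl]-4,4-dimethylcyclobutyl}-3-(3,5-dimethoxyphenoxy)pent-2-enoate | C=CCCC1(OCCO1)[C@H]2CC(C)(C)[C@@H]2CC/C(Oc3cc(OC)cc(OC)c3)=C/C(=O)OC
F5 | step 11 | (2Z)-5-{(1R,2S)-2-[2-(but-3-en-1-yl)-1,3-dioxolan-2-yl]-4,4-dimethylcyclobutyl}-3-(3,5-dimethoxyphenoxy)pent-2-en-1-ol | C=CCCC1(OCCO1)[C@H]2CC(C)(C)[C@@H]2CC/C(Oc3cc(OC)cc(OC)c3)=C/CO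
F6 | step 22 | 4-phenyl-2H-chromene with C4=C5 double bond, C1 dioxolane (6R,9R,10S) | C12(OCCO1)CCC3=C(c6ccccc6)c4c(OC)cc(OC)cc4O[C@]3(C)CC[C@@H]5[C@@H]2CC5(C)C
F7 | step 1 | 1-phenylethylammonium (1R,2R)-2-(but-3-yn-1-yl)-3,3-dimethylcyclobutane-1-carboxylate (the amine is one enantiomer, drawn without its configuration) | CC([NH3+])c1ccccc1.[O-]C(=O)[C@@H]1CC(C)(C)[C@@H]1CCC#C
F8 | step 26 | bis-deformyl dimethyl ether of the target | C=C1CC[C@H]2[C@@H](c3ccccc3)c3c(OC)cc(OC)cc3O[C@]2(C)CC[C@@H]2[C@@H]1CC2(C)C
F9 | step 26 | bis-deformyl target (5,7-dihydroxychroman) | C=C1CC[C@H]2[C@@H](c3ccccc3)c3c(O)cc(O)cc3O[C@]2(C)CC[C@@H]2[C@@H]1CC2(C)C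
A1 | alternative 1 | (4E)-1-[(1S,2R)-3,3-dimethyl-2-(3-oxobutyl)cyclobutyl]-5-phenylpent-4-en-1-one | O=C(CC/C=C/c1ccccc1)[C@H]2CC(C)(C)[C@@H]2CCC(C)=O
A2 | alternative 1 | tetracyclic C1 ketone, 5,7-dimethyl ether | O=C1CC[C@H]2[C@@H](c3ccccc3)c3c(OC)cc(OC)cc3O[C@]2(C)CC[C@@H]2[C@@H]1CC2(C)C
A3 | alternative 2 | cis-fused 2-vinylbicyclo[3.2.0]heptan-2-ol with the (E)-alkenyl group on the neighbouring carbon, both on the convex face | C=C[C@]1(O)[C@H](/C(C)=C/[C@@H](c2ccccc2)c2c(OC)cc(OC)cc2OC)C[C@@H]2[C@H]1CC2(C)C
A4 | alternative 2 | cis-fused (Z)-cyclononenone with C4 and C5 in place | O=C1CC[C@@H]([C@@H](c2ccccc2)c2c(OC)cc(OC)cc2OC)/C(C)=C\C[C@@H]2[C@H]1CC2(C)C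
A5 | alternative 3 | open-chain chroman with vinyl on C4 and 1-iodovinyl on C10 | C=C[C@H]1[C@@H](c2ccccc2)c2c(OC)cc(OC)cc2O[C@]1(C)CC[C@@H]1[C@@H](C(I)=C)CC1(C)C
A6 | alternative 3 | bis-deformyl dimethyl ether of the target | C=C1CC[C@H]2[C@@H](c3ccccc3)c3c(OC)cc(OC)cc3O[C@]2(C)CC[C@@H]2[C@@H]1CC2(C)C
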